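**Plan**

1. Retrosynthesis: the quinone is taken back (oxidation level, O-benzyl) to its hydroquinone. Ring B is cut at C6'–C1' (ring CH to the neighbouring carbonyl carbon) and re-closed as a temporary four-membered ring between C1' and C4'. The resulting 4-(1-substituted vinyl)-4-hydroxy-2,3-dimethoxycyclobutenone is cut at C4'–C5' into dimethyl squarate and a 2-lithio-1-alkene.
2. Enabling feature: ring B is a six-membered carbocycle whose four contiguous oxygenated carbons (C1'=O, C2'–OMe, C3'–OMe, C4'=O) are the four carbons of squaric ester. C5' (bearing chroman C3) and C6'–H are a 1,1-disubstituted vinyl group.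
3. The vinyl anion goes back by a Shapiro reaction to a methyl ketone and to (3R)-chroman-3-carboxylic acid. The pyran ring is cut at C3–H/C4–H (hydrogenation) and at O1–C2/C3–C4 (oxa-Michael/aldol) to a salicylaldehyde and acrylonitrile.
4. Forward order: ring A (commercial arene, fourth oxygen by Elbs oxidation), then the pyran ring, the stereocentre, the vinyllithium, the cyclobutenone, ring B by 4π opening/6π closure, and last the quinone.
5. Stereochemistry: C3 comes from catalyst-controlled asymmetric hydrogenation of the 2H-chromene-3-carboxylic acid. The carbinol centre formed in the squarate addition arises as both epimers, and both converge in the ring expansion.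

Key step: step 10

Assumption: the sense of induction in step 5 is taken to follow that of this catalyst class with 2H-chromene-3-carboxylic acids, so the ligand antipode that delivers the 3R acid is used; the 3R acid, amide and ketone have the same spatial arrangement at C3 as the 3S target, the descriptor changing only with substituent priority.

**Step 1**
Reactants: 1 2-hydroxy-3,4-dimethoxybenzaldehyde
Product: 3 2,5-dihydroxy-3,4-dimethoxybenzaldehyde, via aryl sulfate 2 (not isolated)
Conditions: K2S2O8 (1.1 equiv), NaOH (10% aq), 0 °C to rt; then HCl (aq), 80 °C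
Reagents that add atoms: potassium peroxodisulfate, [K+].[K+].[O-]S(=O)(=O)OOS(=O)(=O)[O-]
Why: Elbs persulfate oxidation, in which the phenoxide attacks peroxodisulfate through its free para carbon (C5) and acid hydrolysis of the aryl sulfate frees the second phenol, as is classical for the closely related 2-hydroxy-3,4-dimethoxyacetophenone.

**Step 2**
Reactants: 3 2,5-dihydroxy-3,4-dimethoxybenzaldehyde
Product: 4 5-(benzyloxy)-2-hydroxy-3,4-dimethoxybenzaldehyde
Conditions: BnBr (1.05 equiv), K2CO3 (1.1 equiv), acetone, reflux, argon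
Reagents that add atoms: benzyl bromide, BrCc1ccccc1
Why: Williamson ether synthesis that should be selective for the 5-OH, because the 2-OH is held in a hydrogen bond to the aldehyde and its phenoxide is the weaker nucleophile; the benzyl group also keeps a free phenol away from the later ketene.

**Step 3**
Reactants: 4 5-(benzyloxy)-2-hydroxy-3,4-dimethoxybenzaldehyde; 5 acrylonitrile
Product: 6 6-(benzyloxy)-7,8-dimethoxy-2H-chromene-3-carbonitrile
Conditions: DABCO (0.5 equiv), acrylonitrile (neat, excess), 80 °C
Reagents that add atoms: none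
Why: DABCO-mediated oxa-Michael/Baylis–Hillman-type aldol condensation of a salicylaldehyde with acrylonitrile, the standard entry to 2H-chromene-3-carbonitriles, which closes the pyran ring with loss of water.

**Step 4**
Reactants: 6 6-(benzyloxy)-7,8-dimethoxy-2H-chromene-3-carbonitrile
Product: 7 6-(benzyloxy)-7,8-dimethoxy-2H-chromene-3-carboxylic acid
Conditions: NaOH (10% aq), reflux; then HCl (aq) to pH 2
Reagents that add atoms: water, O; sodium hydroxide, [Na+].[OH-]
Why: alkaline nitrile hydrolysis, routine for 2H-chromene-3-carbonitriles, to which the aryl ethers are inert.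

**Step 5**
Reactants: 7 6-(benzyloxy)-7,8-dimethoxy-2H-chromene-3-carboxylic acid
Product: 8 (3R)-6-(benzyloxy)-7,8-dimethoxychromane-3-carboxylic acid
Conditions: H2 (6 atm), [Ir(cod)(SIPHOX)][B(3,5-(CF3)2C6H3)4] (1 mol%, ligand antipode chosen for the 3R acid), Et3N (0.5 equiv), MeOH, 45 °C
Reagents that add atoms: none
Why: carboxylate-directed iridium-catalysed asymmetric hydrogenation of an α,β-unsaturated acid, a reaction class established for 2H-chromene-3-carboxylic acids, in which the chiral spiro phosphine–oxazoline ligand fixes the face of hydrogen delivery to C3/C4 and so sets C3, while the homogeneous catalyst leaves the benzyl ether alone.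

**Step 6**
Reactants: 8 (3R)-6-(benzyloxy)-7,8-dimethoxychromane-3-carboxylic acid
Product: 10 (3R)-6-(benzyloxy)-N,7,8-trimethoxy-N-methylchromane-3-carboxamide, via acyl imidazolide 9 (not isolated)
Conditions: CDI (1.1 equiv), CH2Cl2, rt, 1 h; then MeNHOMe·HCl (1.3 equiv), rt
Reagents that add atoms: N,O-dimethylhydroxylamine hydrochloride, CNOC.Cl
Why: amide formation through the acyl imidazolide under near-neutral conditions, chosen so that C3 (alpha to the carbonyl and beta to the aryloxy group) meets no strong base.

**Step 7**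
Reactants: 10 (3R)-6-(benzyloxy)-N,7,8-trimethoxy-N-methylchromane-3-carboxamide
Product: 11 1-[(3R)-6-(benzyloxy)-7,8-dimethoxychroman-3-yl]ethan-1-one
Conditions: MeMgBr (1.5 equiv), THF, 0 °C; cold aq NH4Cl
Reagents that add atoms: methylmagnesium bromide, C[Mg]Br
Why: Weinreb ketone synthesis, which stops at the ketone and releases it only in the buffered quench, so that neither epimerisation nor retro-oxa-Michael opening at C3 should occur.

**Step 8**
Reactants: 11 1-[(3R)-6-(benzyloxy)-7,8-dimethoxychroman-3-yl]ethan-1-one
Product: 12 N'-{(1E)-1-[(3S)-6-(benzyloxy)-7,8-dimethoxychroman-3-yl]ethylidene}-2,4,6-tri(propan-2-yl)benzenesulfonohydrazide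
Conditions: TrisNHNH2 (1.05 equiv), THF, rt, no acid catalyst
Reagents that add atoms: 2,4,6-triisopropylbenzenesulfonohydrazide, CC(C)c1cc(C(C)C)c(S(=O)(=O)NN)c(C(C)C)c1
Why: hydrazone condensation of a methyl ketone, which should give the E isomer (sulfonamide nitrogen syn to the methyl group, anti to the branched chroman carbon) as needed for the next step.

**Step 9**
Reactants: 12 the trisylhydrazone; 13 dimethyl squarate (3,4-dimethoxycyclobut-3-ene-1,2-dione)
Product: 15 4-{1-[(3S)-6-(benzyloxy)-7,8-dimethoxychroman-3-yl]ethenyl}-4-hydroxy-2,3-dimethoxycyclobut-2-en-1-one (both epimers at the carbinol carbon), via vinyllithium 14 (not isolated)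
Conditions: n-BuLi (2.05 equiv), THF, −78 °C, then 0 °C until N2 evolution ends; cannulation into 13 (1.2 equiv), THF, −78 °C; aq NH4Cl at −78 °C
Reagents that add atoms: none
Why: Shapiro reaction, in which the second deprotonation takes place at the methyl group syn to the sulfonamide nitrogen (not at C3) and loss of sulfinate and N2 gives the 1-substituted vinyllithium, followed by 1,2-addition to one of the two equivalent carbonyl groups of the squaric ester, as known for 2-lithiopropene; the new carbinol centre is not controlled and need not be.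

**Step 10**
Reactants: 15 the 4-alkenyl-4-hydroxycyclobutenone
Product: 18 5-[(3S)-6-(benzyloxy)-7,8-dimethoxychroman-3-yl]-2,3-dimethoxybenzene-1,4-diol, via dienylketene 16 (not isolated), via cyclohexadienone 17 (not isolated)
Conditions: degassed toluene (0.02 M), 110 °C, argon; concentrated under argon and used at once
Reagents that add atoms: none
Why: Heating should open the strained cyclobutenone by conrotatory 4π cleavage of the C1–C4 bond to the dienylketene 16, whose ketene carbon then bonds to the terminal CH2 of the vinyl group to give the cyclohexa-2,4-dienone 17, which enolises to the aromatic hydroquinone. The closest known reaction type is the thermal ring expansion of 4-alkenyl-4-hydroxycyclobutenones made from squaric esters to hydroquinones, the alkenyl counterpart of the Moore rearrangement. Ring B closes by a disrotatory 6π electrocyclisation of a hexatriene (ketene C=C, C(OMe)=C(OH), C=CH2) whose six atoms all become ring atoms. No stereocentre is created: the carbinol centre of 15 is destroyed, so both epimers converge, and chroman C3 is a spectator under neutral thermal conditions. The step needs the ring opening to turn the vinyl group inward (cis to the ketene), which the donor hydroxyl secures by rotating outward, and the placement of the substituent at C5' and of H at C6' is fixed because the vinyl CH2 is the only triene terminus. Release of ring strain and aromatisation drive the sequence, and dilution together with the absence of a free phenol should suppress intermolecular trapping of the ketene.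

**Step 11**
Reactants: 18 the O-benzyl hydroquinone
Product: 20 5-[(3S)-6-hydroxy-7,8-dimethoxy-3,4-dihydro-2H-chromen-3-yl]-2,3-dimethoxycyclohexa-2,5-diene-1,4-dione, via debenzylated hydroquinone 19 (not isolated)
Conditions: H2 (1 atm), Pd/C (10 wt%), EtOAc, rt; filtration under argon; Ag2O (1.5 equiv), Et2O, rt; base-free work-up
Reagents that add atoms: none
Why: hydrogenolysis of the aryl benzyl ether followed by dehydrogenation of the ring B hydroquinone with Ag2O, which should spare the far less oxidisable para-alkoxyphenol of ring A; base is avoided because C3–H of the quinone is vinylogously acidic.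

**Compound list**

1 | 2-hydroxy-3,4-dimethoxybenzaldehyde | O=Cc1ccc(OC)c(OC)c1O | starting material
2 | potassium 5-formyl-4-hydroxy-2,3-dimethoxyphenyl sulfate | O=Cc1cc(OS(=O)(=O)[O-])c(OC)c(OC)c1O.[K+] | intermediate
3 | 2,5-dihydroxy-3,4-dimethoxybenzaldehyde | O=Cc1cc(O)c(OC)c(OC)c1O | intermediate
4 | 5-(benzyloxy)-2-hydroxy-3,4-dimethoxybenzaldehyde | O=Cc1cc(OCc2ccccc2)c(OC)c(OC)c1O | intermediate
5 | acrylonitrile | C=CC#N | starting material
6 | 6-(benzyloxy)-7,8-dimethoxy-2H-chromene-3-carbonitrile | N#CC1=Cc2cc(OCc3ccccc3)c(OC)c(OC)c2OC1 | intermediate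
7 | 6-(benzyloxy)-7,8-dimethoxy-2H-chromene-3-carboxylic acid | OC(=O)C1=Cc2cc(OCc3ccccc3)c(OC)c(OC)c2OC1 | intermediate
8 | (3R)-6-(benzyloxy)-7,8-dimethoxychromane-3-carboxylic acid | OC(=O)[C@H]1COc2c(cc(OCc3ccccc3)c(OC)c2OC)C1 | intermediate
9 | [(3R)-6-(benzyloxy)-7,8-dimethoxychroman-3-yl](1H-imidazol-1-yl)methanone | O=C([C@H]1COc2c(cc(OCc3ccccc3)c(OC)c2OC)C1)n1ccnc1 | intermediate
10 | (3R)-6-(benzyloxy)-N,7,8-trimethoxy-N-methylchromane-3-carboxamide | CON(C)C(=O)[C@H]1COc2c(cc(OCc3ccccc3)c(OC)c2OC)C1 | intermediate
11 | 1-[(3R)-6-(benzyloxy)-7,8-dimethoxychroman-3-yl]ethan-1-one | CC(=O)[C@H]1COc2c(cc(OCc3ccccc3)c(OC)c2OC)C1 | intermediate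
12 | N'-{(1E)-1-[(3S)-6-(benzyloxy)-7,8-dimethoxychroman-3-yl]ethylidene}-2,4,6-tri(propan-2-yl)benzenesulfonohydrazide | C/C(=N\NS(=O)(=O)c1c(C(C)C)cc(C(C)C)cc1C(C)C)[C@H]1COc2c(cc(OCc3ccccc3)c(OC)c2OC)C1 | intermediate
13 | dimethyl squarate (3,4-dimethoxycyclobut-3-ene-1,2-dione) | COC1=C(OC)C(=O)C1=O | starting material
14 | {1-[(3S)-6-(benzyloxy)-7,8-dimethoxychroman-3-yl]ethenyl}lithium | [Li]C(=C)[C@H]1COc2c(cc(OCc3ccccc3)c(OC)c2OC)C1 | intermediate
15 | 4-{1-[(3S)-6-(benzyloxy)-7,8-dimethoxychroman-3-yl]ethenyl}-4-hydroxy-2,3-dimethoxycyclobut-2-en-1-one (both carbinol epimers) | COC1=C(OC)C(O)(C(=C)[C@H]2COc3c(cc(OCc4ccccc4)c(OC)c3OC)C2)C1=O | intermediate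
16 | (3Z)-5-[(3S)-6-(benzyloxy)-7,8-dimethoxychroman-3-yl]-4-hydroxy-2,3-dimethoxyhexa-1,3,5-trien-1-one | O=C=C(OC)/C(OC)=C(/O)C(=C)[C@H]1COc2c(cc(OCc3ccccc3)c(OC)c2OC)C1 | intermediate
17 | 5-[(3S)-6-(benzyloxy)-7,8-dimethoxychroman-3-yl]-4-hydroxy-2,3-dimethoxycyclohexa-2,4-dien-1-one | COC1=C(OC)C(O)=C([C@H]2COc3c(cc(OCc4ccccc4)c(OC)c3OC)C2)CC1=O | intermediate
18 | 5-[(3S)-6-(benzyloxy)-7,8-dimethoxychroman-3-yl]-2,3-dimethoxybenzene-1,4-diol | COc1c(OC)c(O)c([C@H]2COc3c(cc(OCc4ccccc4)c(OC)c3OC)C2)cc1O | intermediate
19 | 5-[(3S)-6-hydroxy-7,8-dimethoxychroman-3-yl]-2,3-dimethoxybenzene-1,4-diol | COc1c(OC)c(O)c([C@H]2COc3c(cc(O)c(OC)c3OC)C2)cc1O | intermediate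
20 | 5-[(3S)-6-hydroxy-7,8-dimethoxy-3,4-dihydro-2H-chromen-3-yl]-2,3-dimethoxycyclohexa-2,5-diene-1,4-dione | COC1=C(OC)C(=O)C([C@H]2COc3c(cc(O)c(OC)c3OC)C2)=CC1=O | target

**Count**

Total steps: 11. Longest linear sequence: 11 steps (from 1; 5 and 13 are bought).

**Steps most likely to fail**

Step 9. The alkyllithium may deprotonate the hydrazone on the C3 side or metalate the benzyl ether or arene. That would erase the C3 configuration through beta-elimination of the aryloxide, and fragmentation to the vinyllithium may also stay incomplete. The fallback sets out from Weinreb amide 10 and makes the same vinyllithium by halogen–lithium exchange. DIBAL-H (THF, −78 °C) should give (3R)-6-(benzyloxy)-7,8-dimethoxychromane-3-carbaldehyde F1, which is used crude under neutral conditions. CBr4/PPh3 with 2,6-lutidine (CH2Cl2, 0 °C) should give the dibromoalkene (3S)-6-(benzyloxy)-3-(2,2-dibromoethenyl)-7,8-dimethoxychromane F2. n-BuLi (2.1 equiv, THF, −78 °C; Corey–Fuchs sequence) then aq NH4Cl should give the alkyne (3S)-6-(benzyloxy)-3-ethynyl-7,8-dimethoxychromane F3. Alpha-selective hydroalumination with DIBAL-H and Ni(dppp)Cl2 (3 mol%, THF, 0 °C to rt) followed by NBS should give the 2-bromoalkene (3R)-6-(benzyloxy)-3-(1-bromoethenyl)-7,8-dimethoxychromane F4. t-BuLi (2.0 equiv, Et2O, −78 °C) should then give vinyllithium 14, where the route is rejoined before the addition to 13.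

Step 10. The ring opening may turn the hydroxyl inward, or the hydroxy ketene may be intercepted (lactonisation to a furanone, intermolecular acylation), or the hydroquinone may decompose oxidatively at the reaction temperature. The fallback again sets out from Weinreb amide 10, which is taken to the alkyne F3 as described under step 9. Deprotonation of F3 with n-BuLi (THF, −78 °C) and addition to 13 should give the alkynyl carbinol 4-{[(3S)-6-(benzyloxy)-7,8-dimethoxychroman-3-yl]ethynyl}-4-hydroxy-2,3-dimethoxycyclobut-2-en-1-one F5. Heating F5 in toluene or p-xylene (Moore rearrangement: 4π opening, closure to a diradical, hydrogen transfer) should give directly, at the quinone oxidation level, the O-benzyl quinone 5-[(3S)-6-(benzyloxy)-7,8-dimethoxychroman-3-yl]-2,3-dimethoxycyclohexa-2,5-diene-1,4-dione F6. H2 over Pd/C should reduce the quinone and cleave the benzyl ether to give 19, where the route is rejoined before the Ag2O oxidation.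

Step 5. Face selection may be insufficient, or turnover slow, with this tetra-oxygenated substrate, leaving material of low enantiomeric purity. The fallback sets out from acid 7 and replaces asymmetric catalysis by classical resolution. Hydrogenation with the achiral complex [Ir(cod)(PCy3)(py)]PF6 (H2, CH2Cl2, rt) should give the racemic acid rac-6-(benzyloxy)-7,8-dimethoxychromane-3-carboxylic acid F7. Crystallisation with 1-phenylethylamine from EtOH/EtOAc should give the salt 1-phenylethylammonium (3R)-6-(benzyloxy)-7,8-dimethoxychromane-3-carboxylate F8; the amine enantiomer used is the one that gives the less soluble salt with the 3R acid. Aqueous HCl should then release acid 8, where the route is rejoined.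

**Further compounds**

F1 | step 9 | (3R)-6-(benzyloxy)-7,8-dimethoxychromane-3-carbaldehyde | O=C[C@H]1COc2c(cc(OCc3ccccc3)c(OC)c2OC)C1
F2 | step 9 | (3S)-6-(benzyloxy)-3-(2,2-dibromoethenyl)-7,8-dimethoxychromane | BrC(Br)=C[C@H]1COc2c(cc(OCc3ccccc3)c(OC)c2OC)C1
F3 | step 9 | (3S)-6-(benzyloxy)-3-ethynyl-7,8-dimethoxychromane | C#C[C@H]1COc2c(cc(OCc3ccccc3)c(OC)c2OC)C1
F4 | step 9 | (3R)-6-(benzyloxy)-3-(1-bromoethenyl)-7,8-dimethoxychromane | C=C(Br)[C@H]1COc2c(cc(OCc3ccccc3)c(OC)c2OC)C1
F5 | step 10 | 4-{[(3S)-6-(benzyloxy)-7,8-dimethoxychroman-3-yl]ethynyl}-4-hydroxy-2,3-dimethoxycyclobut-2-en-1-one | COC1=C(OC)C(O)(C#C[C@H]2COc3c(cc(OCc4ccccc4)c(OC)c3OC)C2)C1=O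
F6 | step 10 | 5-[(3S)-6-(benzyloxy)-7,8-dimethoxychroman-3-yl]-2,3-dimethoxycyclohexa-2,5-diene-1,4-dione | COC1=C(OC)C(=O)C([C@H]2COc3c(cc(OCc4ccccc4)c(OC)c3OC)C2)=CC1=O
F7 | step 5 | rac-6-(benzyloxy)-7,8-dimethoxychromane-3-carboxylic acid | OC(=O)C1COc2c(cc(OCc3ccccc3)c(OC)c2OC)C1
F8 | step 5 | 1-phenylethylammonium (3R)-6-(benzyloxy)-7,8-dimethoxychromane-3-carboxylate (the amine, a single enantiomer, is drawn without its configuration) | CC([NH3+])c1ccccc1.[O-]C(=O)[C@H]1COc2c(cc(OCc3ccccc3)c(OC)c2OC)C1
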